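## Retrosynthetic overview

1. Aristophenone A (24) ⇐ hydroxide deprotection of 23 ⇐ C3 aroylation of the O-methyl tri-prenyl core 19 with aroyl chloride 22 ⇐ side-chain adjustment of bicyclic diester 16 (metathesis at C5, ester to prenyl at C7).
2. 16 ⇐ acyclic anhydride 14 in one operation: ring A (C1–C2–C3–C4–C5–C9) forms first through the C9–C5 bond, ring B (C1–C9–C5–C6–C7–C8) second through the C8–C7 bond.
3. Enabling feature: C9 and C8 are both bonded to C1, so C9–C1–C8 plus one extra carboxyl carbon on C8 can be carried as a 2,2-dimethylsuccinic anhydride ring (acyl donor for C9, then the carboxylate from which C8 becomes a radical); C5 bears two CH2–CH= chains in the target (its prenyl group and C6–C7), so it enters as a non-stereogenic CH with two identical enoate arms.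
4. 14 ⇐ 12, whose quaternary C1 (the only stereocentre before the key step) comes from palladium-catalysed asymmetric prenylation of β-keto ester 11 ⇐ Claisen union of succinate 2 with acid 9 (from cyclopent-3-enecarboxylic acid 3).
5. Atom numbers C1–C9 are those of the bicyclo[3.3.1]nonane skeleton of the target and are used for all intermediates.

Key step: step 9

Remark: the sense of induction of the Trost ligand in step 7 is assumed; the ligand enantiomer that delivers (3R)-12 is the one to be used, and nothing else in the route depends on this choice.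

## Route

Step 1
Reactants: 1 2,2-dimethylbutanedioic acid (2,2-dimethylsuccinic acid)
Product: 2 bis[2-(trimethylsilyl)ethyl] 2,2-dimethylbutanedioate
Conditions: Me3SiCH2CH2OH (2.4 equiv), DCC (2.3 equiv), DMAP (0.2 equiv), CH2Cl2, 0 °C to rt
Reagents that add atoms: 2-(trimethylsilyl)ethanol, C[Si](C)(C)CCO
Why: Steglich esterification gives the diester, whose fluoride-labile ester groups should later be removable without acid or hydroxide; no stereocentre is formed.

Step 2
Reactants: 3 cyclopent-3-ene-1-carboxylic acid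
Product: 5 (4E)-6-methoxy-2-[(2E)-4-methoxy-4-oxobut-2-en-1-yl]-6-oxohex-4-enoic acid, via dialdehyde acid 4 (not isolated)
Conditions: O3, CH2Cl2/MeOH (4:1), −78 °C; PPh3 (1.1 equiv), −78 °C to rt; then Ph3P=CHCO2Me (3.2 equiv), rt
Reagents that add atoms: methyl (triphenylphosphoranylidene)acetate, COC(=O)C=P(c1ccccc1)(c1ccccc1)c1ccccc1
Why: Ozonolysis with reductive work-up and in situ Wittig olefination with the stabilised ylide should give the E,E-bis-enoate, in which the former ring carbon (the future C5) carries two identical arms and is therefore not a stereocentre.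

Step 3
Reactants: 5 (4E)-6-methoxy-2-[(2E)-4-methoxy-4-oxobut-2-en-1-yl]-6-oxohex-4-enoic acid
Product: 7 dimethyl (2E,7E)-5-{3-oxo-3-[2-(trimethylsilyl)ethoxy]propanoyl}nona-2,7-dienedioate, via acyl Meldrum's acid 6 (not isolated)
Conditions: Meldrum's acid (1.1 equiv), DCC (1.1 equiv), DMAP (1.2 equiv), CH2Cl2, 0 °C to rt; filter; then Me3SiCH2CH2OH (1.5 equiv), toluene, 80 °C
Reagents that add atoms: 2,2-dimethyl-1,3-dioxane-4,6-dione (Meldrum's acid), CC1(C)OC(=O)CC(=O)O1; 2-(trimethylsilyl)ethanol, C[Si](C)(C)CCO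
Why: Meldrum's acid route to β-keto esters: carbodiimide C-acylation, then thermolysis to the acylketene, which the silyl alcohol traps under neutral conditions.

Step 4
Reactants: 7 dimethyl (2E,7E)-5-{3-oxo-3-[2-(trimethylsilyl)ethoxy]propanoyl}nona-2,7-dienedioate
Product: 8 dimethyl (2E,7E)-5-{(1E)-1-methoxy-3-oxo-3-[2-(trimethylsilyl)ethoxy]prop-1-en-1-yl}nona-2,7-dienedioate
Conditions: HC(OMe)3 (5 equiv), TsOH·H2O (5 mol %), MeOH/CH2Cl2, rt
Reagents that add atoms: trimethyl orthoformate, COC(OC)OC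
Why: Acid-catalysed ketalisation of the β-keto ester and loss of methanol should give the thermodynamically preferred E-β-methoxy enoate, which places the enol ether oxygen on the future C4 and leaves the future C5–H as the only ketone-type acidic proton.

Step 5
Reactants: 8 dimethyl (2E,7E)-5-{(1E)-1-methoxy-3-oxo-3-[2-(trimethylsilyl)ethoxy]prop-1-en-1-yl}nona-2,7-dienedioate
Product: 9 (2E,6E)-3,8-dimethoxy-4-[(2E)-4-methoxy-4-oxobut-2-en-1-yl]-8-oxoocta-2,6-dienoic acid
Conditions: Bu4NF (1.5 equiv), THF, 0 °C to rt; then cold 1 M HCl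
Reagents that add atoms: none
Why: Fluoride-induced β-elimination of the 2-(trimethylsilyl)ethyl ester should free the acid while the methyl enoates and the enol ether stay intact.

Step 6
Reactants: 2 bis[2-(trimethylsilyl)ethyl] 2,2-dimethylbutanedioate (2.0 equiv); 9 (2E,6E)-3,8-dimethoxy-4-[(2E)-4-methoxy-4-oxobut-2-en-1-yl]-8-oxoocta-2,6-dienoic acid
Product: 11 bis[2-(trimethylsilyl)ethyl] 3-{(2E,6E)-3,8-dimethoxy-4-[(2E)-4-methoxy-4-oxobut-2-en-1-yl]-8-oxoocta-2,6-dienoyl}-2,2-dimethylbutanedioate (racemic at C3), via acid chloride 10 (not isolated)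
Conditions: 9, 1-chloro-N,N,2-trimethylprop-1-en-1-amine (1.1 equiv), CH2Cl2, 0 °C; separately 2, LiN(i-Pr)2 (2.0 equiv), THF, −78 °C; then the acid chloride solution, −78 °C, 1 h; aq NH4Cl
Reagents that add atoms: none
Why: Crossed Claisen acylation: the acid is converted to its chloride under neutral conditions (Ghosez reagent) and C-acylates the lithium enolate of 2, which has only one enolisable position; the second equivalent of enolate deprotonates the more acidic product, and the new centre is racemic and labile at this stage.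

Step 7
Reactants: 11 bis[2-(trimethylsilyl)ethyl] 3-{(2E,6E)-3,8-dimethoxy-4-[(2E)-4-methoxy-4-oxobut-2-en-1-yl]-8-oxoocta-2,6-dienoyl}-2,2-dimethylbutanedioate
Product: 12 bis[2-(trimethylsilyl)ethyl] (3R)-3-{(2E,6E)-3,8-dimethoxy-4-[(2E)-4-methoxy-4-oxobut-2-en-1-yl]-8-oxoocta-2,6-dienoyl}-2,2-dimethyl-3-(3-methylbut-2-en-1-yl)butanedioate
Conditions: prenyl acetate (1.5 equiv), Pd2(dba)3·CHCl3 (2.5 mol %), (R,R)-DACH-phenyl Trost ligand (7.5 mol %), 1,1,3,3-tetramethylguanidine (1.2 equiv), toluene, 0 °C to rt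
Reagents that add atoms: 3-methylbut-2-en-1-yl acetate (prenyl acetate), CC(=O)OCC=C(C)C
Why: Tsuji–Trost asymmetric allylic alkylation of the stabilised β-keto ester enolate: attack at the unsubstituted terminus of the 1,1-dimethylallyl palladium complex gives the linear prenyl group, and the chiral pocket of the ligand selects one enolate face, which sets the quaternary C1.

Step 8
Reactants: 12 bis[2-(trimethylsilyl)ethyl] (3R)-3-{(2E,6E)-3,8-dimethoxy-4-[(2E)-4-methoxy-4-oxobut-2-en-1-yl]-8-oxoocta-2,6-dienoyl}-2,2-dimethyl-3-(3-methylbut-2-en-1-yl)butanedioate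
Product: 14 dimethyl (2E,7E)-5-{(1E)-3-[(3R)-4,4-dimethyl-3-(3-methylbut-2-en-1-yl)-2,5-dioxooxolan-3-yl]-1-methoxy-3-oxoprop-1-en-1-yl}nona-2,7-dienedioate, via dicarboxylate salt 13 (not isolated)
Conditions: Bu4NF (2.4 equiv), THF, 0 °C; then (CF3CO)2O (1.2 equiv), −20 to 0 °C
Reagents that add atoms: none
Why: Fluoride-induced cleavage of both silylethyl esters and dehydrative closure through the mixed trifluoroacetic anhydride (5-exo-trig acyl substitution, favoured by full substitution) should give the succinic anhydride without ever freeing the β-keto acid; C1 is not touched.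

Step 9
Reactants: 14 dimethyl (2E,7E)-5-{(1E)-3-[(3R)-4,4-dimethyl-3-(3-methylbut-2-en-1-yl)-2,5-dioxooxolan-3-yl]-1-methoxy-3-oxoprop-1-en-1-yl}nona-2,7-dienedioate
Product: 16 methyl (2E)-4-[(1R,5S,7S)-4-methoxy-7-(2-methoxy-2-oxoethyl)-8,8-dimethyl-1-(3-methylbut-2-en-1-yl)-2,9-dioxobicyclo[3.3.1]non-3-en-5-yl]but-2-enoate, via monocyclic caesium carboxylate 15 (not isolated)
Conditions: Cs2CO3 (1.2 equiv), [Ir(dF(CF3)ppy)2(dtbbpy)]PF6 (1 mol %), dry degassed DMF, 4 Å MS, 450 nm LEDs, 35 °C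
Reagents that add atoms: none
Why: Proposed new method: Cs2CO3 reversibly removes C5–H, the most acidic proton of 14 (γ to the C2 ketone through the C3=C4 enol ether), and the γ-carbon of the dienolate attacks the anhydride carbonyl C9, closing ring A by a 6-(enolendo)-exo-trig Claisen acylation that is irreversible because the leaving group is the carboxylate on C8 (intermediate 15); the closest known reactions are the γ-acylation of vinylogous-ester dienolates and the opening of cyclic anhydrides by enolates. Since this carboxylate does not exist before the C9–C5 bond, the radical can only be made once ring A is there: the excited iridium photocatalyst oxidises it, CO2 is lost, and the tertiary C8 radical adds to C7, the β-carbon of an enoate arm, in a 6-exo-trig Giese cyclisation that closes ring B, after which the reduced photocatalyst turns the α-ester radical into an enolate that hydrogencarbonate protonates, so that the base is returned (closest known reaction: photoredox decarboxylative conjugate addition of tertiary carboxylates). C1 is already set and decides the sense of the bicycle, and C5 becomes a stereocentre without a selectivity problem, because its two arms are identical and only the arm on the same face of ring A as the C8 radical can reach it. C7 is set in a chair-like transition state of the forming cyclohexanone in which the CH–CO2Me end of the alkene is equatorial (exo), the axial position pointing into the C2–C4 bridge. The step needs C- and not O-acylation, which the substrate secures because the enolate oxygen sits on C2 and could reach C9 only through a four-membered ring, and it needs the C5 dienolate and not an ester dienolate of the arms to react, which the weak carbonate base (equilibrium deprotonation at the most acidic site) and the much higher acylating power of the anhydride secure. It also needs 6-exo addition to the enoate before the tertiary radical is quenched or shifts an acyl group, which the polarity match (nucleophilic radical, electron-poor alkene) and the 1,3-diaxial proximity of C8 and the arm secure.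

Step 10
Reactants: 16 methyl (2E)-4-[(1R,5S,7S)-4-methoxy-7-(2-methoxy-2-oxoethyl)-8,8-dimethyl-1-(3-methylbut-2-en-1-yl)-2,9-dioxobicyclo[3.3.1]non-3-en-5-yl]but-2-enoate
Product: 17 methyl [(1R,5S,7S)-4-methoxy-8,8-dimethyl-1,5-bis(3-methylbut-2-en-1-yl)-2,9-dioxobicyclo[3.3.1]non-3-en-7-yl]acetate
Conditions: 2-methylbut-2-ene (50 equiv), second-generation Grubbs catalyst (10 mol %), CH2Cl2, 40 °C, sealed tube
Reagents that add atoms: 2-methylbut-2-ene, CC=C(C)C
Why: Olefin cross metathesis should exchange the =CH–CO2Me end of the remaining enoate arm for =CMe2, while the prenyl group on C1 can only be regenerated under these conditions; no stereocentre changes.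

Step 11
Reactants: 17 methyl [(1R,5S,7S)-4-methoxy-8,8-dimethyl-1,5-bis(3-methylbut-2-en-1-yl)-2,9-dioxobicyclo[3.3.1]non-3-en-7-yl]acetate
Product: 18 [(1R,5S,7S)-4-methoxy-8,8-dimethyl-1,5-bis(3-methylbut-2-en-1-yl)-2,9-dioxobicyclo[3.3.1]non-3-en-7-yl]acetaldehyde
Conditions: i-Bu2AlH (1.1 equiv), CH2Cl2, −78 °C; MeOH, then aq potassium sodium tartrate
Reagents that add atoms: none
Why: Partial reduction of the unhindered methyl ester through the aluminium hemiacetal that is stable at −78 °C; the C9 ketone is shielded by two quaternary carbons and the C2 vinylogous ester carbonyl is deactivated and neopentylic.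

Step 12
Reactants: 18 [(1R,5S,7S)-4-methoxy-8,8-dimethyl-1,5-bis(3-methylbut-2-en-1-yl)-2,9-dioxobicyclo[3.3.1]non-3-en-7-yl]acetaldehyde
Product: 19 (1R,5S,7R)-4-methoxy-8,8-dimethyl-1,5,7-tris(3-methylbut-2-en-1-yl)bicyclo[3.3.1]non-3-ene-2,9-dione
Conditions: i-PrPPh3I (1.5 equiv), n-BuLi (1.4 equiv), THF, 0 °C; then 18, −78 °C to rt
Reagents that add atoms: isopropyltriphenylphosphonium iodide, CC(C)[P+](c1ccccc1)(c1ccccc1)c1ccccc1.[I-]
Why: Wittig olefination with the non-stabilised isopropylidene ylide completes the third prenyl group without a geometry issue; C7 is not acidic and keeps its configuration (the descriptor changes only through the priority rules).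

Step 13
Reactants: 20 3,4-dihydroxybenzoic acid
Product: 21 tert-butyldimethylsilyl 3,4-bis[(tert-butyldimethylsilyl)oxy]benzoate
Conditions: t-BuMe2SiCl (3.5 equiv), imidazole (7 equiv), DMF, rt
Reagents that add atoms: tert-butyl(chloro)dimethylsilane, CC(C)(C)[Si](C)(C)Cl
Why: Silylation of both phenols and the carboxyl group with silyl chloride and imidazole; no stereocentre.

Step 14
Reactants: 21 tert-butyldimethylsilyl 3,4-bis[(tert-butyldimethylsilyl)oxy]benzoate
Product: 22 3,4-bis[(tert-butyldimethylsilyl)oxy]benzoyl chloride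
Conditions: (COCl)2 (1.3 equiv), DMF (cat.), CH2Cl2, 0 °C to rt; evaporate, use crude
Reagents that add atoms: oxalyl chloride, O=C(Cl)C(=O)Cl
Why: Direct conversion of a silyl ester into the acid chloride by the Vilsmeier chloride under neutral conditions, which should leave the aryl silyl ethers intact.

Step 15
Reactants: 19 (1R,5S,7R)-4-methoxy-8,8-dimethyl-1,5,7-tris(3-methylbut-2-en-1-yl)bicyclo[3.3.1]non-3-ene-2,9-dione; 22 3,4-bis[(tert-butyldimethylsilyl)oxy]benzoyl chloride
Product: 23 (1S,5S,7R)-3-{3,4-bis[(tert-butyldimethylsilyl)oxy]benzoyl}-4-methoxy-8,8-dimethyl-1,5,7-tris(3-methylbut-2-en-1-yl)bicyclo[3.3.1]non-3-ene-2,9-dione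
Conditions: lithium 2,2,6,6-tetramethylpiperidide (1.5 equiv, from the amine and n-BuLi), THF, −78 °C; then 22 (1.6 equiv), −78 to −40 °C
Reagents that add atoms: none
Why: Lithiation of the vinylic α-position C3 of the vinylogous ester (the only acidic C–H, both bridgeheads being quaternary) with a hindered lithium amide and C-acylation by the aroyl chloride; the C1 descriptor changes only through the priority rules.

Step 16
Reactants: 23 (1S,5S,7R)-3-{3,4-bis[(tert-butyldimethylsilyl)oxy]benzoyl}-4-methoxy-8,8-dimethyl-1,5,7-tris(3-methylbut-2-en-1-yl)bicyclo[3.3.1]non-3-ene-2,9-dione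
Product: 24 aristophenone A, (1S,5S,7R)-3-(3,4-dihydroxybenzoyl)-4-hydroxy-8,8-dimethyl-1,5,7-tris(3-methylbut-2-en-1-yl)bicyclo[3.3.1]non-3-ene-2,9-dione
Conditions: LiOH·H2O (10 equiv), dioxane/H2O (4:1), degassed, 90 °C; then cold 1 M HCl to pH 4
Reagents that add atoms: lithium hydroxide, [Li+].[OH-]
Why: Addition–elimination of hydroxide at C4 of the vinylogous ester (loss of methoxide) with simultaneous cleavage of both aryl silyl ethers should give the hydrogen-bonded enol; no stereocentre can epimerise (C1 and C5 quaternary, C7 not acidic).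

## Compound list

1 | 2,2-dimethylbutanedioic acid | CC(C)(CC(=O)O)C(=O)O | starting material
2 | bis[2-(trimethylsilyl)ethyl] 2,2-dimethylbutanedioate | C[Si](C)(C)CCOC(=O)CC(C)(C)C(=O)OCC[Si](C)(C)C | intermediate
3 | cyclopent-3-ene-1-carboxylic acid | OC(=O)C1CC=CC1 | starting material
4 | 4-oxo-2-(2-oxoethyl)butanoic acid (dialdehyde acid) | OC(=O)C(CC=O)CC=O | intermediate (not isolated)
5 | (4E)-6-methoxy-2-[(2E)-4-methoxy-4-oxobut-2-en-1-yl]-6-oxohex-4-enoic acid | OC(=O)C(C/C=C/C(=O)OC)C/C=C/C(=O)OC | intermediate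
6 | dimethyl (2E,7E)-5-[(2,2-dimethyl-4,6-dioxo-1,3-dioxan-5-yl)carbonyl]nona-2,7-dienedioate (acyl Meldrum's acid) | CC1(C)OC(=O)C(C(=O)C(C/C=C/C(=O)OC)C/C=C/C(=O)OC)C(=O)O1 | intermediate (not isolated)
7 | dimethyl (2E,7E)-5-{3-oxo-3-[2-(trimethylsilyl)ethoxy]propanoyl}nona-2,7-dienedioate | C[Si](C)(C)CCOC(=O)CC(=O)C(C/C=C/C(=O)OC)C/C=C/C(=O)OC | intermediate
8 | dimethyl (2E,7E)-5-{(1E)-1-methoxy-3-oxo-3-[2-(trimethylsilyl)ethoxy]prop-1-en-1-yl}nona-2,7-dienedioate | C[Si](C)(C)CCOC(=O)/C=C(/OC)C(C/C=C/C(=O)OC)C/C=C/C(=O)OC | intermediate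
9 | (2E,6E)-3,8-dimethoxy-4-[(2E)-4-methoxy-4-oxobut-2-en-1-yl]-8-oxoocta-2,6-dienoic acid | OC(=O)/C=C(/OC)C(C/C=C/C(=O)OC)C/C=C/C(=O)OC | intermediate
10 | (2E,6E)-3,8-dimethoxy-4-[(2E)-4-methoxy-4-oxobut-2-en-1-yl]-8-oxoocta-2,6-dienoyl chloride | ClC(=O)/C=C(/OC)C(C/C=C/C(=O)OC)C/C=C/C(=O)OC | intermediate (not isolated)
11 | bis[2-(trimethylsilyl)ethyl] 3-{(2E,6E)-3,8-dimethoxy-4-[(2E)-4-methoxy-4-oxobut-2-en-1-yl]-8-oxoocta-2,6-dienoyl}-2,2-dimethylbutanedioate (racemic at C3) | C[Si](C)(C)CCOC(=O)C(C(=O)/C=C(/OC)C(C/C=C/C(=O)OC)C/C=C/C(=O)OC)C(C)(C)C(=O)OCC[Si](C)(C)C | intermediate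
12 | bis[2-(trimethylsilyl)ethyl] (3R)-3-{(2E,6E)-3,8-dimethoxy-4-[(2E)-4-methoxy-4-oxobut-2-en-1-yl]-8-oxoocta-2,6-dienoyl}-2,2-dimethyl-3-(3-methylbut-2-en-1-yl)butanedioate | C[Si](C)(C)CCOC(=O)[C@@](CC=C(C)C)(C(=O)/C=C(/OC)C(C/C=C/C(=O)OC)C/C=C/C(=O)OC)C(C)(C)C(=O)OCC[Si](C)(C)C | intermediate
13 | bis(tetrabutylammonium) (3R)-3-{(2E,6E)-3,8-dimethoxy-4-[(2E)-4-methoxy-4-oxobut-2-en-1-yl]-8-oxoocta-2,6-dienoyl}-2,2-dimethyl-3-(3-methylbut-2-en-1-yl)butanedioate | CCCC[N+](CCCC)(CCCC)CCCC.CCCC[N+](CCCC)(CCCC)CCCC.[O-]C(=O)[C@@](CC=C(C)C)(C(=O)/C=C(/OC)C(C/C=C/C(=O)OC)C/C=C/C(=O)OC)C(C)(C)C(=O)[O-] | intermediate (not isolated)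
14 | dimethyl (2E,7E)-5-{(1E)-3-[(3R)-4,4-dimethyl-3-(3-methylbut-2-en-1-yl)-2,5-dioxooxolan-3-yl]-1-methoxy-3-oxoprop-1-en-1-yl}nona-2,7-dienedioate | O=C1OC(=O)C(C)(C)[C@]1(CC=C(C)C)C(=O)/C=C(/OC)C(C/C=C/C(=O)OC)C/C=C/C(=O)OC | intermediate
15 | caesium 2-[(1R)-4-methoxy-5,5-bis[(2E)-4-methoxy-4-oxobut-2-en-1-yl]-1-(3-methylbut-2-en-1-yl)-2,6-dioxocyclohex-3-en-1-yl]-2-methylpropanoate | [Cs+].O=C1[C@](CC=C(C)C)(C(C)(C)C(=O)[O-])C(=O)C=C(OC)C1(C/C=C/C(=O)OC)C/C=C/C(=O)OC | intermediate (not isolated)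
16 | methyl (2E)-4-[(1R,5S,7S)-4-methoxy-7-(2-methoxy-2-oxoethyl)-8,8-dimethyl-1-(3-methylbut-2-en-1-yl)-2,9-dioxobicyclo[3.3.1]non-3-en-5-yl]but-2-enoate (C7 chain exo, away from the C2–C4 bridge) | COC(=O)C[C@@H]1C[C@]2(C/C=C/C(=O)OC)C(=O)[C@@](CC=C(C)C)(C(=O)C=C2OC)C1(C)C | intermediate
17 | methyl [(1R,5S,7S)-4-methoxy-8,8-dimethyl-1,5-bis(3-methylbut-2-en-1-yl)-2,9-dioxobicyclo[3.3.1]non-3-en-7-yl]acetate | COC(=O)C[C@@H]1C[C@]2(CC=C(C)C)C(=O)[C@@](CC=C(C)C)(C(=O)C=C2OC)C1(C)C | intermediate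
18 | [(1R,5S,7S)-4-methoxy-8,8-dimethyl-1,5-bis(3-methylbut-2-en-1-yl)-2,9-dioxobicyclo[3.3.1]non-3-en-7-yl]acetaldehyde | O=CC[C@@H]1C[C@]2(CC=C(C)C)C(=O)[C@@](CC=C(C)C)(C(=O)C=C2OC)C1(C)C | intermediate
19 | (1R,5S,7R)-4-methoxy-8,8-dimethyl-1,5,7-tris(3-methylbut-2-en-1-yl)bicyclo[3.3.1]non-3-ene-2,9-dione | CC(C)=CC[C@@H]1C[C@]2(CC=C(C)C)C(=O)[C@@](CC=C(C)C)(C(=O)C=C2OC)C1(C)C | intermediate
20 | 3,4-dihydroxybenzoic acid | O=C(O)c1ccc(O)c(O)c1 | starting material
21 | tert-butyldimethylsilyl 3,4-bis[(tert-butyldimethylsilyl)oxy]benzoate | CC(C)(C)[Si](C)(C)OC(=O)c1ccc(O[Si](C)(C)C(C)(C)C)c(O[Si](C)(C)C(C)(C)C)c1 | intermediate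
22 | 3,4-bis[(tert-butyldimethylsilyl)oxy]benzoyl chloride | CC(C)(C)[Si](C)(C)Oc1ccc(C(=O)Cl)cc1O[Si](C)(C)C(C)(C)C | intermediate
23 | (1S,5S,7R)-3-{3,4-bis[(tert-butyldimethylsilyl)oxy]benzoyl}-4-methoxy-8,8-dimethyl-1,5,7-tris(3-methylbut-2-en-1-yl)bicyclo[3.3.1]non-3-ene-2,9-dione | CC(C)=CC[C@@H]1C[C@]2(CC=C(C)C)C(=O)[C@@](CC=C(C)C)(C(=O)C(C(=O)c3ccc(O[Si](C)(C)C(C)(C)C)c(O[Si](C)(C)C(C)(C)C)c3)=C2OC)C1(C)C | intermediate
24 | aristophenone A, (1S,5S,7R)-3-(3,4-dihydroxybenzoyl)-4-hydroxy-8,8-dimethyl-1,5,7-tris(3-methylbut-2-en-1-yl)bicyclo[3.3.1]non-3-ene-2,9-dione | CC(C)=CC[C@@H]1C[C@]2(CC=C(C)C)C(=O)[C@@](CC=C(C)C)(C(=O)C(C(=O)c3ccc(O)c(O)c3)=C2O)C1(C)C | target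

## Step count and risks

Total step count: 16. Longest linear sequence: 13 steps (from 3 to 24: steps 2 to 12, then 15 and 16).

Steps most likely to fail:

Step 9 (proposed new method). The acyl transfer under carbonate may be slower than opening of the anhydride by adventitious water or than base-induced Michael reactions between the two enoate arms. The tertiary radical may also be reduced, or shift an acyl group, before it cyclises. The fallback separates the two events and uses only known reactions. From 14, the Claisen acylation is run alone (Cs2CO3, DMF, dark, then cold 1 M HCl) and the acid 2-[(1R)-4-methoxy-5,5-bis[(2E)-4-methoxy-4-oxobut-2-en-1-yl]-1-(3-methylbut-2-en-1-yl)-2,6-dioxocyclohex-3-en-1-yl]-2-methylpropanoic acid F1 is isolated. F1 is coupled with N-hydroxyphthalimide (N,N'-diisopropylcarbodiimide, cat. DMAP) to the redox-active ester, its 1,3-dioxoisoindolin-2-yl ester F2. Reductive photocatalytic decarboxylation of F2 [Ru(bpy)3(PF6)2 (1 mol %), Hantzsch ester, CH2Cl2, blue LEDs] generates the same C8 radical, which cyclises 6-exo and takes hydrogen from the Hantzsch ester. The route is rejoined at 16.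

Step 7. Facial discrimination at the crowded acyclic enolate may be poor, or C-allylation next to the CMe2 group may be sluggish. The fallback replaces asymmetric catalysis by resolution. From 11, prenylation with an achiral catalyst [Pd(PPh3)4, prenyl acetate, tetramethylguanidine] gives racemic bis[2-(trimethylsilyl)ethyl] 3-acyl-2,2-dimethyl-3-(3-methylbut-2-en-1-yl)butanedioate F3. The enantiomers are separated by preparative supercritical-fluid chromatography on a chiral stationary phase. The (3R)-enantiomer is 12 and rejoins the route; the (3S)-enantiomer of 12 F4 is set aside.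

Step 10. The electron-poor 1,2-disubstituted enoate may not engage the ruthenium alkylidene before the catalyst decomposes. The fallback changes the alkene type before metathesis. From 16, i-Bu2AlH (5 equiv, CH2Cl2, −78 to −40 °C) reduces both esters and gives (1R,5S,7S)-7-(2-hydroxyethyl)-5-[(2E)-4-hydroxybut-2-en-1-yl]-4-methoxy-8,8-dimethyl-1-(3-methylbut-2-en-1-yl)bicyclo[3.3.1]non-3-ene-2,9-dione F5. Its allylic alcohol arm is a far better metathesis partner; exchange with 2-methylbut-2-ene (second-generation Grubbs catalyst) gives (1R,5S,7S)-7-(2-hydroxyethyl)-4-methoxy-8,8-dimethyl-1,5-bis(3-methylbut-2-en-1-yl)bicyclo[3.3.1]non-3-ene-2,9-dione F6. Dess–Martin periodinane oxidises the primary alcohol of F6 to aldehyde 18, where the route is rejoined (steps 10 and 11 are replaced).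

Further compounds
F1 | step 9 | 2-[(1R)-4-methoxy-5,5-bis[(2E)-4-methoxy-4-oxobut-2-en-1-yl]-1-(3-methylbut-2-en-1-yl)-2,6-dioxocyclohex-3-en-1-yl]-2-methylpropanoic acid | O=C1[C@](CC=C(C)C)(C(C)(C)C(=O)O)C(=O)C=C(OC)C1(C/C=C/C(=O)OC)C/C=C/C(=O)OC
F2 | step 9 | 1,3-dioxoisoindolin-2-yl 2-[(1R)-4-methoxy-5,5-bis[(2E)-4-methoxy-4-oxobut-2-en-1-yl]-1-(3-methylbut-2-en-1-yl)-2,6-dioxocyclohex-3-en-1-yl]-2-methylpropanoate | O=C1[C@](CC=C(C)C)(C(C)(C)C(=O)ON2C(=O)c3ccccc3C2=O)C(=O)C=C(OC)C1(C/C=C/C(=O)OC)C/C=C/C(=O)OC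
F3 | step 7 | racemic bis[2-(trimethylsilyl)ethyl] 3-{(2E,6E)-3,8-dimethoxy-4-[(2E)-4-methoxy-4-oxobut-2-en-1-yl]-8-oxoocta-2,6-dienoyl}-2,2-dimethyl-3-(3-methylbut-2-en-1-yl)butanedioate | C[Si](C)(C)CCOC(=O)C(CC=C(C)C)(C(=O)/C=C(/OC)C(C/C=C/C(=O)OC)C/C=C/C(=O)OC)C(C)(C)C(=O)OCC[Si](C)(C)C
F4 | step 7 | (3S)-enantiomer of 12 | C[Si](C)(C)CCOC(=O)[C@](CC=C(C)C)(C(=O)/C=C(/OC)C(C/C=C/C(=O)OC)C/C=C/C(=O)OC)C(C)(C)C(=O)OCC[Si](C)(C)C
F5 | step 10 | (1R,5S,7S)-7-(2-hydroxyethyl)-5-[(2E)-4-hydroxybut-2-en-1-yl]-4-methoxy-8,8-dimethyl-1-(3-methylbut-2-en-1-yl)bicyclo[3.3.1]non-3-ene-2,9-dione | OCC[C@@H]1C[C@]2(C/C=C/CO)C(=O)[C@@](CC=C(C)C)(C(=O)C=C2OC)C1(C)C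
F6 | step 10 | (1R,5S,7S)-7-(2-hydroxyethyl)-4-methoxy-8,8-dimethyl-1,5-bis(3-methylbut-2-en-1-yl)bicyclo[3.3.1]non-3-ene-2,9-dione | OCC[C@@H]1C[C@]2(CC=C(C)C)C(=O)[C@@](CC=C(C)C)(C(=O)C=C2OC)C1(C)C
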